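Molar seconds are what Friday's flask spends, so count them before you look inside.

common to all: substrate 0.10 M; partner 0.0900 M; free catalyst 2.5 mM; time 8.0 min
- Friday's: temperature 40 °C
- Tuesday's: temperature 0 °C
- Monday's: temperature 20 °C

    catalyst intermediate C → catalyst intermediate D (k1 = 0.363 s⁻¹, Ea1 = 74.0 kJ mol⁻¹)
    substrate + catalyst intermediate A → catalyst intermediate B (k2 = 15.7 M⁻¹ s⁻¹, Ea2 = 54.0 kJ mol⁻¹)
    partner + free catalyst → catalyst intermediate A (k3 = 5.73 M⁻¹ s⁻¹, Ea3 = 59.0 kJ mol⁻¹)
    catalyst intermediate D → free catalyst + product (k4 = 0.380 s⁻¹, Ea4 = 83.0 kJ mol⁻¹)
    catalyst intermediate B → released group + catalyst intermediate C (k5 = 0.493 s⁻¹, Ea5 = 83.0 kJ mol⁻¹)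
    (constants at 40 °C)

- the best flask by amount of product, in percent of the substrate charged; "all alike" if 1.5 percentage points covers them all (Friday's / Tuesday's / Monday's / all alike)
- amount of product at the end, in percent of the substrate charged, Friday's
- amount of product at the end, in percent of the substrate charged, Tuesday's
- amount of product at the end, in percent of the substrate charged, Monday's

- all constants are for 40 °C and move with temperature by the activation energies

Here is what is in the flask. Partner binds free catalyst to give catalyst intermediate A. Substrate joins to give catalyst intermediate B, which sheds released group and becomes catalyst intermediate C. That turns into catalyst intermediate D, which gives product and returns free catalyst. Each turn uses one partner and one substrate. Partner is the limiting reagent, 0.0900 M against 0.10 M of substrate.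

Now freeze what barely moves. The catalyst total stays constant, and I take each intermediate as made as fast as it is used. One turn then takes the sum of its step times. In Friday's flask the three steps without a reagent give 7.41 s, and at the starting charges the whole turn takes 9.99 s.

Catalyst charge times time gives 1.20 M·s. Call that the catalyst budget. At Friday's starting turn time it buys 0.120 M, more than the partner charge. But turns lengthen as the reagents fall. On this reckoning the cost has three pieces: the constant part times the partner used, the log of partner's fall over the rate constant of its step, and the log of substrate's fall over the rate constant of its step.

By my reckoning, Friday's partner down to 7.14% of its charge costs 1.20 M·s, about the budget. So when you come, expect partner used in Friday's flask equal to 83.6% of the substrate charged, with product a little behind it. I reckoned no cold flask. Don't cool Friday's: every constant shrinks in the cold, and the budget stays the same.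

The forecast names Friday's as best, with 83.3% there, 15.4% on Monday's and 0.72% on Tuesday's. Unlike my figure, its Friday's number takes off what “remains held in intermediates”.

The flasks gave 83.1% on Friday's, 15.5% on Monday's and 0.732% on Tuesday's, so Friday's is best. The falling level of partner is the main reason Friday's stood at that figure at the end, since with partner held at its charge the run gives 98.3%. Friday's partner at the end, 6.9% of its charge, costs 1.21 M·s, against a budget of 1.20 M·s. A neighbour of Friday's with 0.0043 M of free catalyst has a budget of 2.06 M·s, and the 0.077% of partner it leaves costs 2.06 M·s, with product at 89.9%.

Its constants are those of an exercise, and the outcome is calculated.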